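**Plan**

- Locants: C1 lactone O–CH; C2=C3 E-olefin (Me on C3); C4 acetoxy CH; C5–C6 epoxide (Me on C6); C7, C8 CH2; C9 angeloyloxy CH; C10 ring-fusion CH; C11, C12, C13 = lactone α-carbon, C=O, exocyclic CH2.
- Retrosynthesis: remove the O9 angelate, the O4 acetate, the C11=C13 methylene and the epoxide oxygen; cut the ring bond C6–C7; then cut O1–C12 (lactone), C1–C2, C4–C5 and C9–C10.
- Forward: fragment A (C1, C7–C12) comes from an anti-aldol of a succinate imide with acrolein; fragment B (C2–C6 with both methyls) from propargyl alcohol and propyne. They are joined at C1–C2; the γ-lactone closes first, then the ten-membered carbocycle at C6–C7, then the epoxide.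
- Enabling feature: the fully substituted epoxide carbon C6 descends from a Z-trisubstituted C5=C6 olefin and its ring neighbour C7 is a plain methylene, so C6–C7 is an sp2–sp3 bond between a Z-vinyl iodide and the alkylborane of a terminal C7=C8 vinyl group.
- Stereochemistry: C9/C10 from the auxiliary-controlled anti-aldol; C1 from Felkin–Anh ketone reduction; C4 from ligand-controlled alkynylation; C5/C6 from C4–OH-directed epoxidation of the Z olefin; E olefin from syn-carboalumination, Z olefin from trans-hydrosilylation and iododesilylation.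

Key step: step 12

Remark 1: (S,S)-ProPhenol/Me2Zn is taken to add the alkynyl group to the Si face of the enal; if the sense is opposite, the (R,R)-ligand is used.
Remark 2: the MgCl2-catalysed aldol of the (S)-benzyl oxazolidinone is taken to react through the chelated Z-enolate on the face opposite benzyl (alkylation sense); if not, the enantiomeric auxiliary is used.
Remark 3: CIP labels refer to the locants above; the label at C10 switches between R and S with the O9 substituent and the C1 oxidation level, and the label at C4 switches with the nature of C5, in both cases without change of geometry.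

**Step 1**
Reactants: 1 mono-tert-butyl succinate (4-tert-butoxy-4-oxobutanoic acid); 2 (4S)-4-benzyl-1,3-oxazolidin-2-one
Product: 4 tert-butyl 4-[(4S)-4-benzyl-2-oxo-1,3-oxazolidin-3-yl]-4-oxobutanoate, via mixed pivalic anhydride 3 (not isolated)
Conditions: PivCl, Et3N, THF, −20 °C; then 2, LiCl, −20 → 23 °C
Reagents that add atoms: none
Why: N-acylation of the oxazolidinone through a mixed pivalic anhydride is a standard imide formation in which the hindered pivaloyl carbonyl is not attacked, and no stereocentre is made.

**Step 2**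
Reactants: 4 succinate imide; 5 acrolein
Product: 7 tert-butyl (3R,4R)-3-[(4S)-4-benzyl-2-oxo-1,3-oxazolidine-3-carbonyl]-4-hydroxyhex-5-enoate (anti-aldol; C9 R, C10 R), via trimethylsilyl ether 6 (not isolated)
Conditions: MgCl2 (20 mol %), Et3N, TMSCl, EtOAc, 23 °C; then 1 M HCl–THF, 23 °C
Reagents that add atoms: none
Why: the magnesium-catalysed direct anti-aldol of N-acyl oxazolidinones with non-enolisable unsaturated aldehydes should set C10 and C9 together, the chelated Z-enolate being attacked on the face opposite the benzyl group and silylation of the aldolate driving turnover, while the tert-butyl ester resists lactonisation by the new hydroxyl.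

**Step 3**
Reactants: 7 anti-aldol adduct
Product: 8 tert-butyl (3R,4R)-4-hydroxy-3-[methoxy(methyl)carbamoyl]hex-5-enoate
Conditions: Me(MeO)NH·HCl, AlMe3, CH2Cl2, −15 → 0 °C; aqueous potassium sodium tartrate work-up
Reagents that add atoms: N,O-dimethylhydroxylamine hydrochloride, CNOC.Cl
Why: aluminium-amide transamination of a β-hydroxy imide (Weinreb amide formation) is assisted by the free β-hydroxyl, cleaves only the exocyclic imide carbonyl, leaves the hindered tert-butyl ester and touches no stereocentre.

**Step 4**
Reactants: 8 hydroxy Weinreb amide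
Product: 10 (3R,4R)-4-[tert-butyl(dimethyl)silyl]oxy-3-[methoxy(methyl)carbamoyl]hex-5-enoic acid, via silyl ether silyl ester 9 (not isolated)
Conditions: TBSOTf (3 equiv), 2,6-lutidine, CH2Cl2, 0 → 23 °C; then AcOH–THF–H2O, 23 °C
Reagents that add atoms: tert-butyldimethylsilyl trifluoromethanesulfonate, CC(C)(C)[Si](C)(C)OS(=O)(=O)C(F)(F)F
Why: the silyl triflate silylates the secondary allylic alcohol and, in excess, exchanges the tert-butyl ester for a silyl ester with loss of isobutene (known silyl-triflate cleavage of tert-butyl esters), and dilute aqueous acid then hydrolyses only the labile silyl ester.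

**Step 5**
Reactants: 11 propargyl alcohol
Product: 13 (E)-3-iodo-2-methylprop-2-en-1-ol, via vinylalane 12 (not isolated)
Conditions: AlMe3, Cp2ZrCl2 (25 mol %), CH2Cl2, 0 → 23 °C; then I2, THF, −30 → 0 °C
Reagents that add atoms: trimethylaluminium, C[Al](C)C; iodine, II
Why: Negishi carboalumination adds methyl and aluminium syn across the terminal alkyne with methyl on the internal carbon, and iodinolysis with retention gives the E vinyl iodide (iodine cis to methyl).

**Step 6**
Reactants: 13 iodo allylic alcohol
Product: 14 (E)-3-iodo-2-methylprop-2-enal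
Conditions: MnO2, CH2Cl2, 23 °C
Reagents that add atoms: none
Why: MnO2 oxidation of a primary allylic alcohol gives the enal without touching the vinyl iodide or the olefin geometry.

**Step 7**
Reactants: 14 iodo enal; 15 propyne
Product: 16 (1E,3S)-1-iodo-2-methylhex-1-en-4-yn-3-ol
Conditions: (S,S)-ProPhenol (20 mol %), Ph3P=O (40 mol %), Me2Zn, toluene, 0 → 4 °C
Reagents that add atoms: none
Why: the dinuclear zinc ProPhenol-catalysed alkynylation of α,β-unsaturated aldehydes adds the in-situ methyl(propynyl)zinc to the Si face of the enal inside the chiral dizinc pocket, which sets C4, and the vinyl iodide is inert to Me2Zn.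

**Step 8**
Reactants: 16 iodo enynol; 10 Weinreb amide acid
Product: 20 (3R,5E,7R)-3-[(1R)-1-[tert-butyl(dimethyl)silyl]oxyprop-2-en-1-yl]-7-hydroxy-6-methyl-4-oxodec-5-en-8-ynoic acid (C1 ketone; C4 R, C9 R, C10 R), via dilithio alkoxide vinyllithium 17 (not isolated), via sodium carboxylate 18 (not isolated), via tetrahedral N-methoxy-N-methyl adduct 19 (not isolated)
Conditions: 16 (1.5 equiv), MeLi then t-BuLi, Et2O, −78 °C; 10, NaH, THF, 0 °C; combined at −78 → −40 °C; aq. NH4Cl, then 1 M HCl to pH 3
Reagents that add atoms: none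
Why: iodine–lithium exchange with retention of the E geometry gives a vinyllithium whose hydroxyl is masked as the alkoxide, and this adds once to the Weinreb amide through the stable chelated adduct (Weinreb ketone synthesis) while the carboxylate is inert at low temperature, forming C1–C2 without a new stereocentre.

**Step 9**
Reactants: 20 enone acid
Product: 22 cis-γ-lactone enynol (1S,4R,9R,10S; 2E): C1 bears the (E)-CH=C(Me)–CH(OH)–C≡C–Me chain and C10 the CH(OTBS)–CH=CH2 group, via hydroxy acid 21 (not isolated)
Conditions: LiBH(s-Bu)3 (L-Selectride, 3.5 equiv), THF, −78 °C; aq. NH4Cl, 1 M HCl to pH 3; then PPTS (cat.), CH2Cl2, 23 °C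
Reagents that add atoms: none
Why: Felkin–Anh 1,2-reduction of the β,β-disubstituted enone by the bulky hydride anti to the C9 branch on C10, reinforced by 1,3-induction from the β-silyloxy group, should set C1 with O1 anti to C11 and syn to O9, after which the γ-hydroxy acid closes the cis-fused lactone on mild acidification (5-exo-trig lactonisation).

**Step 10**
Reactants: 22 lactone enynol
Product: 23 Z-vinylsilane lactone (1S,4S,9R,10S; 2E,5Z; SiEt3 on C6 cis to C4)
Conditions: [Cp*Ru(MeCN)3]PF6 (5 mol %), Et3SiH, CH2Cl2, 0 → 23 °C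
Reagents that add atoms: triethylsilane, CC[SiH](CC)CC
Why: cationic ruthenium-catalysed trans-hydrosilylation of an internal propargylic alcohol adds H and Si anti with silicon on the alkyne carbon distal to the hydroxyl (C6), giving the Z-vinylsilane, while the alkenes and the lactone are not engaged.

**Step 11**
Reactants: 23 Z-vinylsilane
Product: 24 Z-vinyl iodide lactone with terminal vinyl group (1S,4S,9R,10S; 2E,5Z; iodine on C6 cis to C4; free C4–OH; C9–OTBS)
Conditions: NIS, (CF3)2CHOH, 0 °C
Reagents that add atoms: N-iodosuccinimide, O=C1CCC(=O)N1I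
Why: electrophilic ipso-iododesilylation of the vinylsilane in hexafluoroisopropanol proceeds with retention of geometry through the β-silyl cation, and the β-silicon effect makes the vinylsilane far more reactive towards the iodonium source than the other olefins.

**Step 12 (key step)**
Reactants: 24 Z-vinyl iodide lactone
Product: 26 ten-membered 2E,5Z-dienol cis-fused to the saturated γ-lactone (1S,4S,9R,10S; C4–OH; C9–OTBS), via bis-boryl alkylborane 25 (not isolated)
Conditions: 9-BBN (3 equiv), THF, 0 → 23 °C; then slow addition to Pd(dppf)Cl2 (20 mol %), AsPh3, Cs2CO3, DMF–THF–H2O, 50 °C, high dilution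
Reagents that add atoms: none
Why: 9-BBN adds anti-Markovnikov to the monosubstituted C7=C8 vinyl group (boron on C7) and caps the C4 hydroxyl as a borinate; zerovalent palladium formed from Pd(dppf)Cl2 then inserts into the C6–I bond with retention, the base-activated alkylborane transfers C7 to palladium, and reductive elimination forms C6–C7. The closest known reaction type is the intramolecular B-alkyl Suzuki–Miyaura macrocyclisation of an ω-alkenyl vinyl iodide. The ten-membered carbocycle closes by reductive elimination from an eleven-membered palladacycle, a metal-templated closure favoured by slow addition and by the prefolding that the E olefin and the cis-fused lactone impose. No stereocentre is formed, and the Z geometry of C5=C6 needed for the later cis-epoxide is carried through because oxidative addition and reductive elimination are stereoretentive. The step needs hydroboration of the vinyl group in preference to the trisubstituted olefin and the vinyl iodide, which the bulk of 9-BBN secures, and alkyl transfer faster than β-hydride elimination, which the wide bite angle of dppf favours, while the carbonate base leaves the lactone and silyl ether intact.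

**Step 13**
Reactants: 26 macrocyclic dienol lactone
Product: 29 α-methylene lactone dienol (1S,4S,9R,10S; 2E,5Z), via Mannich base 27 (not isolated), via trimethylammonium iodide 28 (not isolated)
Conditions: LDA (2.5 equiv), THF, −78 °C; CH2=NMe2+ I− (Eschenmoser's salt), −78 → 23 °C; then MeI, MeOH, 23 °C; then aq. NaHCO3, CH2Cl2, 23 °C
Reagents that add atoms: Eschenmoser's salt (N,N-dimethylmethyleneiminium iodide), C=[N+](C)C.[I-]
Why: Mannich aminomethylation of the lactone enolate (the C4 alkoxide forms first and is restored on work-up), N-methylation and base-induced β-elimination of trimethylamine is the standard α-methylenation of γ-lactones, and C11 becomes sp2 so no stereocentre is at stake.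

**Step 14**
Reactants: 29 α-methylene lactone dienol
Product: 30 5,6-cis-epoxy alcohol (1S,4R,5R,6S,9R,10S)
Conditions: VO(acac)2 (10 mol %), t-BuOOH (decane), CH2Cl2, 0 → 23 °C
Reagents that add atoms: tert-butyl hydroperoxide, CC(C)(C)OO
Why: in this vanadium-catalysed hydroxyl-directed epoxidation the vanadate ester of the C4 alcohol should deliver oxygen syn across the Z C5=C6 bond (cis-epoxide) on the outer face, where the C4–O bond lies about 45° out of the olefin plane once the ring holds C3 on the inner face, setting C5 and C6, while C2=C3 is deactivated by the allylic lactone oxygen at C1 and the acrylate olefin is electron-poor.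

**Step 15**
Reactants: 30 epoxy alcohol
Product: 31 C4 acetate (1S,4R,5R,6S,9R,10S; C9–OTBS)
Conditions: Ac2O, pyridine, DMAP (cat.), CH2Cl2, 0 °C
Reagents that add atoms: acetic anhydride, CC(=O)OC(C)=O
Why: nucleophile-catalysed acylation of the only free secondary hydroxyl proceeds under conditions that leave the epoxide, the silyl ether and the acrylate untouched.

**Step 16**
Reactants: 31 silyl ether acetate
Product: 32 C9 alcohol (1S,4R,5R,6S,9R,10R)
Conditions: HF·pyridine, pyridine, THF, 0 → 23 °C
Reagents that add atoms: none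
Why: buffered fluoride desilylation removes the secondary TBS ether while the excess pyridine protects the trisubstituted epoxide, the acetate and the α-methylene lactone from acid.

**Step 17**
Reactants: 32 C9 alcohol; 33 angelic acid ((Z)-2-methylbut-2-enoic acid)
Product: 35 CNP0519641.1 (1S,4R,5R,6S,9R,10R; 2E; O4 acetate, O9 angelate), via angelic trichlorobenzoic anhydride 34 (not isolated)
Conditions: 33, 2,4,6-trichlorobenzoyl chloride, Et3N, toluene, 23 °C; then 32, toluene, 75 °C
Reagents that add atoms: none
Why: Yamaguchi-type mixed-anhydride esterification run without a nucleophilic pyridine catalyst acylates the hindered C9 alcohol and avoids the Z to E isomerisation that would give the tiglate.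

**Compound list**

1 | mono-tert-butyl succinate | O=C(O)CCC(=O)OC(C)(C)C | starting material
2 | (4S)-4-benzyl-1,3-oxazolidin-2-one | O=C1N[C@@H](Cc2ccccc2)CO1 | starting material
3 | mixed pivalic anhydride of 1 | CC(C)(C)C(=O)OC(=O)CCC(=O)OC(C)(C)C | intermediate (not isolated)
4 | tert-butyl 4-[(4S)-4-benzyl-2-oxo-1,3-oxazolidin-3-yl]-4-oxobutanoate | CC(C)(C)OC(=O)CCC(=O)N1[C@@H](Cc2ccccc2)COC1=O | intermediate
5 | acrolein | C=CC=O | starting material
6 | trimethylsilyl ether of 7 | C=C[C@@H](O[Si](C)(C)C)[C@@H](CC(=O)OC(C)(C)C)C(=O)N1[C@@H](Cc2ccccc2)COC1=O | intermediate (not isolated)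
7 | tert-butyl (3R,4R)-3-[(4S)-4-benzyl-2-oxo-1,3-oxazolidine-3-carbonyl]-4-hydroxyhex-5-enoate | C=C[C@@H](O)[C@@H](CC(=O)OC(C)(C)C)C(=O)N1[C@@H](Cc2ccccc2)COC1=O | intermediate
8 | tert-butyl (3R,4R)-4-hydroxy-3-[methoxy(methyl)carbamoyl]hex-5-enoate | C=C[C@@H](O)[C@@H](CC(=O)OC(C)(C)C)C(=O)N(C)OC | intermediate
9 | TBS ether TBS ester of the Weinreb amide | C=C[C@@H](O[Si](C)(C)C(C)(C)C)[C@@H](CC(=O)O[Si](C)(C)C(C)(C)C)C(=O)N(C)OC | intermediate (not isolated)
10 | (3R,4R)-4-[tert-butyl(dimethyl)silyl]oxy-3-[methoxy(methyl)carbamoyl]hex-5-enoic acid | C=C[C@@H](O[Si](C)(C)C(C)(C)C)[C@@H](CC(=O)O)C(=O)N(C)OC | intermediate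
11 | propargyl alcohol | C#CCO | starting material
12 | (E)-vinylalane aluminium alkoxide | C[Al](C)/C=C(\C)CO[Al](C)C | intermediate (not isolated)
13 | (E)-3-iodo-2-methylprop-2-en-1-ol | OC/C(C)=C/I | intermediate
14 | (E)-3-iodo-2-methylprop-2-enal | O=C/C(C)=C/I | intermediate
15 | propyne | CC#C | starting material
16 | (1E,3S)-1-iodo-2-methylhex-1-en-4-yn-3-ol | I/C=C(\C)[C@@H](O)C#CC | intermediate
17 | dilithio alkoxide vinyllithium from 16 | [Li]/C=C(\C)[C@@H](O[Li])C#CC | intermediate (not isolated)
18 | sodium carboxylate of 10 | C=C[C@@H](O[Si](C)(C)C(C)(C)C)[C@@H](CC(=O)[O-])C(=O)N(C)OC.[Na+] | intermediate (not isolated)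
19 | tetrahedral N-methoxy-N-methyl adduct | C=C[C@@H](O[Si](C)(C)C(C)(C)C)[C@@H](CC(=O)[O-])C(O[Li])(N(C)OC)/C=C(\C)[C@@H](O[Li])C#CC.[Na+] | intermediate (not isolated)
20 | enone acid (C1 ketone; 2E; C4 R, C9 R, C10 R) | C=C[C@@H](O[Si](C)(C)C(C)(C)C)[C@@H](CC(=O)O)C(=O)/C=C(\C)[C@@H](O)C#CC | intermediate
21 | hydroxy acid (C1 S, C4 R, C9 R, C10 S) | C=C[C@@H](O[Si](C)(C)C(C)(C)C)[C@@H](CC(=O)O)[C@@H](O)/C=C(\C)[C@@H](O)C#CC | intermediate (not isolated)
22 | cis-γ-lactone enynol (1S,4R,9R,10S; 2E) | C=C[C@@H](O[Si](C)(C)C(C)(C)C)[C@H]1CC(=O)O[C@H]1/C=C(\C)[C@@H](O)C#CC | intermediate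
23 | Z-vinylsilane lactone (1S,4S,9R,10S; 2E,5Z) | C=C[C@@H](O[Si](C)(C)C(C)(C)C)[C@H]1CC(=O)O[C@H]1/C=C(\C)[C@@H](O)/C=C(/C)[Si](CC)(CC)CC | intermediate
24 | Z-vinyl iodide lactone with terminal vinyl group (1S,4S,9R,10S; 2E,5Z) | C=C[C@@H](O[Si](C)(C)C(C)(C)C)[C@H]1CC(=O)O[C@H]1/C=C(\C)[C@@H](O)/C=C(/C)I | intermediate
25 | B-alkyl-9-BBN at C7 with O4 borinate | C(C[C@@H](O[Si](C)(C)C(C)(C)C)[C@H]1CC(=O)O[C@H]1/C=C(\C)[C@@H](OB2C3CCCC2CCC3)/C=C(/C)I)B4C5CCCC4CCC5 | intermediate (not isolated)
26 | ten-membered 2E,5Z-dienol fused to the saturated lactone (1S,4S,9R,10S) | C1C(=O)O[C@H]2/C=C(\C)[C@@H](O)/C=C(/C)CC[C@@H](O[Si](C)(C)C(C)(C)C)[C@@H]12 | intermediate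
27 | C11 dimethylaminomethyl lactone (Mannich base) | CN(C)CC1C(=O)O[C@H]2/C=C(\C)[C@@H](O)/C=C(/C)CC[C@@H](O[Si](C)(C)C(C)(C)C)[C@@H]12 | intermediate (not isolated)
28 | C11 trimethylammoniomethyl lactone iodide | C[N+](C)(C)CC1C(=O)O[C@H]2/C=C(\C)[C@@H](O)/C=C(/C)CC[C@@H](O[Si](C)(C)C(C)(C)C)[C@@H]12.[I-] | intermediate (not isolated)
29 | α-methylene lactone dienol (1S,4S,9R,10S; 2E,5Z) | C=C1C(=O)O[C@H]2/C=C(\C)[C@@H](O)/C=C(/C)CC[C@@H](O[Si](C)(C)C(C)(C)C)[C@@H]12 | intermediate
30 | 5,6-cis-epoxy alcohol (1S,4R,5R,6S,9R,10S) | C=C1C(=O)O[C@H]2/C=C(\C)[C@@H](O)[C@H]3O[C@@]3(C)CC[C@@H](O[Si](C)(C)C(C)(C)C)[C@@H]12 | intermediate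
31 | epoxy C4 acetate, C9 TBS ether (1S,4R,5R,6S,9R,10S) | C=C1C(=O)O[C@H]2/C=C(\C)[C@@H](OC(C)=O)[C@H]3O[C@@]3(C)CC[C@@H](O[Si](C)(C)C(C)(C)C)[C@@H]12 | intermediate
32 | epoxy C4 acetate, C9 alcohol (1S,4R,5R,6S,9R,10R) | C=C1C(=O)O[C@H]2/C=C(\C)[C@@H](OC(C)=O)[C@H]3O[C@@]3(C)CC[C@@H](O)[C@@H]12 | intermediate
33 | angelic acid | C/C=C(/C)C(=O)O | starting material
34 | angelic 2,4,6-trichlorobenzoic anhydride | C/C=C(/C)C(=O)OC(=O)c1c(Cl)cc(Cl)cc1Cl | intermediate (not isolated)
35 | CNP0519641.1 (1S,4R,5R,6S,9R,10R; 2E) | C=C1C(=O)O[C@H]2/C=C(\C)[C@@H](OC(C)=O)[C@H]3O[C@@]3(C)CC[C@@H](OC(=O)/C(C)=C\C)[C@@H]12 | target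

**Step count**

Total: 17 steps. Longest linear sequence: 14 steps (steps 1–4 and 8–17); fragment B takes 3 steps (5–7).

**Steps most likely to fail**

Step 12. Protodeboronation or β-hydride elimination of the alkylpalladium species and intermolecular coupling may outpace the strained ten-membered closure. The fallback moves the ring closure to C7=C8. It sets out from 24: Stille coupling with tributyl(vinyl)stannane (Pd(PPh3)4, CuI, DMF) should give the C6-vinyl triene lactone F1. Ring-closing metathesis between the C6 vinyl and the C9 vinyl groups (second-generation Hoveyda–Grubbs catalyst, toluene, high dilution) should give the ten-membered 2E,5Z,7Z-trienol lactone F2. Diimide (2-nitrobenzenesulfonyl hydrazide, Et3N) should then reduce only the disubstituted C7=C8 bond, and the route is rejoined at 26.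

Step 14. Oxygen delivery may go to the wrong face of C5=C6, or to the C2=C3 olefin, which is also allylic to the C4 hydroxyl.

Step 2. Conjugate addition of the magnesium enolate to acrolein and amine-induced polymerisation of acrolein may erode conversion and diastereoselectivity. The fallback uses a well-behaved surrogate aldehyde. It sets out from 4: the same MgCl2/Et3N/TMSCl aldol with (E)-cinnamaldehyde gives the silyl ether of the styryl anti-aldol adduct F3 and, after dilute acid, the styryl anti-aldol adduct F4. Ethenolysis (ethylene, second-generation Hoveyda–Grubbs catalyst, CH2Cl2) trims the styryl group to vinyl and rejoins the route at 7.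

**Further compounds**

F1 | step 12 | C6-vinyl triene lactone | C=C[C@@H](O[Si](C)(C)C(C)(C)C)[C@H]1CC(=O)O[C@H]1/C=C(\C)[C@@H](O)/C=C(/C)C=C
F2 | step 12 | ten-membered 2E,5Z,7Z-trienol lactone | C1C(=O)O[C@H]2/C=C(\C)[C@@H](O)/C=C(/C)\C=C/[C@@H](O[Si](C)(C)C(C)(C)C)[C@@H]12
F3 | step 2 | trimethylsilyl ether of the styryl anti-aldol adduct | c3ccccc3/C=C/[C@@H](O[Si](C)(C)C)[C@@H](CC(=O)OC(C)(C)C)C(=O)N1[C@@H](Cc2ccccc2)COC1=O
F4 | step 2 | styryl anti-aldol adduct | c3ccccc3/C=C/[C@@H](O)[C@@H](CC(=O)OC(C)(C)C)C(=O)N1[C@@H](Cc2ccccc2)COC1=O
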